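**Retrosynthetic overview**

1. Feature: in the hydroazulene (locants used throughout: C1 methylated fusion carbon, C2–C3 CH2, C4 isopropyl carbinol, C5 fusion CH, C6 ester CH, C7 CH2, C8–C9 oxirane with CH3 on C8, C10 CHOH; five-membered ring C1–C5, seven-membered ring C1, C5–C10) the oxygenated C10 is bonded to quaternary C1 and C6 is oxygenated as well. One ether oxygen joining C6 and C10 in a six-membered ring (O, C6, C7, C8, C9, C10) can therefore pass C10 on to C1 across the allyl unit C6–C5=C1.
2. Late disconnections: C6 angelate; C4–isopropyl bond (organocerium addition to the C4 ketone); C5–H and C6–OH (hydroboration of C5=C6); oxirane (hydroxyl-directed epoxidation of C8=C9).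
3. Key disconnection: C1–C10, with C6–O re-formed, back to a 2-(cyclopentenyl)-4-methyl-3,6-dihydro-2H-pyran (ring-enlarging [2,3]-Wittig shift).
4. The dihydropyran comes from ring-closing metathesis of an allyl ether; its single stereocentre C6 comes from asymmetric methallylboration of a cyclopentenecarbaldehyde made from a bought bromoenone.
5. Ring order: cyclopentene (bought), dihydropyran (temporary, step 5), seven-membered carbocycle (step 6), oxirane (step 7).

Key step: step 6

Remark: the locants C1–C10 defined above are also used for the corresponding atoms of the monocyclic precursors, and the CIP descriptors given with these locants refer to them.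

**Route**

Step 1
Reactants: 1 2-bromo-3-methylcyclopent-2-en-1-one
Product: 2 6-bromo-7-methyl-1,4-dioxaspiro[4.4]non-6-ene
Conditions: HOCH2CH2OH, p-TsOH (cat.), benzene, reflux, Dean–Stark
Reagents that add atoms: ethylene glycol, OCCO
Why: Acid-catalysed ketalisation with azeotropic removal of water; the α-bromine keeps the double bond from moving out of the 2,3-position, as is usual for 2-bromoenone ketals.

Step 2
Reactants: 2 6-bromo-7-methyl-1,4-dioxaspiro[4.4]non-6-ene
Product: 5 7-methyl-1,4-dioxaspiro[4.4]non-6-ene-6-carbaldehyde, via vinyllithium 3 (not isolated), via lithium hemiaminal alkoxide 4 (not isolated)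
Conditions: n-BuLi, THF, −78 °C; DMF, −78 to 0 °C; H2O
Reagents that add atoms: N,N-dimethylformamide, CN(C)C=O
Why: Bromine–lithium exchange gives the vinyllithium (a masked α-acylvinyl anion), which is formylated by DMF (Bouveault formylation); the hemiaminal alkoxide collapses to the aldehyde on aqueous work-up and the ketal is inert to the basic conditions.

Step 3
Reactants: 5 7-methyl-1,4-dioxaspiro[4.4]non-6-ene-6-carbaldehyde
Product: 7 (1S)-3-methyl-1-(7-methyl-1,4-dioxaspiro[4.4]non-6-en-6-yl)but-3-en-1-ol, via diisopinocampheylborinate of the alcohol 6 (not isolated)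
Conditions: (−)-Ipc2BOMe [from (+)-α-pinene], CH2=C(CH3)CH2MgCl, Et2O, −78 °C to rt; then 5, −78 °C; then NaOH, H2O2, 0 °C to rt
Reagents that add atoms: 2-methylallylmagnesium chloride, CC(=C)C[Mg]Cl
Why: Brown asymmetric allylboration: the B-(2-methylallyl)diisopinocampheylborane formed in the flask transfers the methallyl group through a closed chair (Zimmerman–Traxler) transition state to the Si face of the aldehyde, as this antipode does with simple aldehydes, which sets C6 as S; oxidative work-up cleaves the borinate.

Step 4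
Reactants: 7 (1S)-3-methyl-1-(7-methyl-1,4-dioxaspiro[4.4]non-6-en-6-yl)but-3-en-1-ol
Product: 9 6-[(1S)-3-methyl-1-(prop-2-en-1-yloxy)but-3-en-1-yl]-7-methyl-1,4-dioxaspiro[4.4]non-6-ene, via sodium alkoxide 8 (not isolated)
Conditions: NaH, THF/DMF, 0 °C; CH2=CHCH2Br, Bu4NI (cat.), 0 °C to rt
Reagents that add atoms: allyl bromide, C=CCBr
Why: Williamson ether synthesis on the sodium alkoxide; the C6–O bond is not broken, so C6 stays S.

Step 5
Reactants: 9 6-[(1S)-3-methyl-1-(prop-2-en-1-yloxy)but-3-en-1-yl]-7-methyl-1,4-dioxaspiro[4.4]non-6-ene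
Product: 10 7-methyl-6-[(2S)-4-methyl-3,6-dihydro-2H-pyran-2-yl]-1,4-dioxaspiro[4.4]non-6-ene
Conditions: second-generation Grubbs catalyst (H2IMes)(PCy3)Cl2Ru=CHPh (5 mol%), CH2Cl2 (0.01 M), 40 °C
Reagents that add atoms: none
Why: Ring-closing metathesis between the monosubstituted allyl alkene and the 1,1-disubstituted methallyl alkene closes the six-membered ether (O, C6, C7, C8, C9, C10) with a trisubstituted C8=C9 bond and loss of ethene; the tetrasubstituted cyclopentene does not react with the catalyst.

Step 6
Reactants: 10 7-methyl-6-[(2S)-4-methyl-3,6-dihydro-2H-pyran-2-yl]-1,4-dioxaspiro[4.4]non-6-ene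
Product: 13 (1S,10R)-10-hydroxy-1,8-dimethyl-hydroazulene-5,8-diene C4 ethylene ketal (bicyclic dienol; C5=C6 and C8=C9), via C10-lithiated dihydropyran 11 (not isolated), via lithium alkoxide of the dienol 12 (not isolated)
Conditions: sec-BuLi (1.3 equiv), THF, −78 to −40 °C; H2O
Reagents that add atoms: none
Why: Proposed new method: sec-BuLi should remove the pseudo-axial C10–H, which is α to oxygen and aligned with the C8=C9 π bond, whereas the C6–H is held in the nodal plane of the cyclopentene by allylic strain against the C1 methyl and the ketal; the α-oxy allyl anion 11 then attacks C1 through a five-centre, six-electron [2,3]-Wittig transition state while C6–O breaks. The closest known reactions are the acyclic [2,3]-Wittig rearrangement of bis-allylic ethers and the ring-contracting [2,3]-shift of macrocyclic bis-allylic ethers; a [2,3]-shift inside a six-membered ether that enlarges the ring has not been shown. The seven-membered carbocycle closes by C1–C10 bond formation across the ether (six-membered ether to seven-membered carbocycle, a net one-atom enlargement) through an 8-oxabicyclo[3.2.1]octene-like arrangement in which the cyclopentenyl group is axial and syn to the axial C10 lone pair. Both new stereocentres are controlled by C6: the shift is suprafacial on C6–C5=C1, so C1 is attacked on the face that carried the C6–O bond (C1 S), and the C7–C8=C9 tether allows only one arrangement at C10 (R) and only the cis C5=C6 alkene. The step needs lithiation at C10 over C6 (secured as stated) and the [2,3] path over the [1,2] and [1,4] shifts, which low temperature should favour because the concerted path needs no C6–O homolysis.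

Step 7
Reactants: 13 (1S,10R)-10-hydroxy-1,8-dimethyl-hydroazulene-5,8-diene C4 ethylene ketal
Product: 14 (1S,8R,9S,10S)-8,9-epoxy-10-hydroxy-1,8-dimethyl-hydroazul-5-ene C4 ethylene ketal (oxirane oxygen syn to 10-OH)
Conditions: VO(acac)2 (3 mol%), t-BuOOH (1.1 equiv), CH2Cl2, 0 °C
Reagents that add atoms: tert-butyl hydroperoxide, CC(C)(C)OO
Why: Hydroxyl-directed vanadium-catalysed epoxidation: the vanadate ester of the C10 alcohol delivers oxygen to the allylic C8=C9 bond much faster than to the homoallylic, ketal-deactivated C5=C6 bond and, as for cycloalkenols of this ring size, syn to the hydroxyl, which sets C8 (R) and C9 (S).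

Step 8
Reactants: 14 (1S,8R,9S,10S)-8,9-epoxy-10-hydroxy-1,8-dimethyl-hydroazul-5-ene C4 ethylene ketal
Product: 16 (1S,5S,6S,8R,9S,10S)-8,9-epoxy-6,10-dihydroxy-1,8-dimethyl-hydroazulane C4 ethylene ketal (trans ring fusion; 6-OH, 10-OH and oxirane oxygen on one face), via bridging oxaborinane 15 (not isolated)
Conditions: BH3·THF (1.1 equiv), THF, −20 °C to rt; then NaOH, H2O2, 0 °C
Reagents that add atoms: hydrogen peroxide, OO
Why: Hydroboration–oxidation: borane first forms the C10 alkoxyborane, whose pseudo-axial C10–O bond lies over the upper face of C5=C6, so B–H should add syn from that face with boron on the less substituted C6 (six-membered oxaborinane) and hydrogen on C5, anti to the C1 methyl, which sets C5 (S, trans fusion) and, after oxidation with retention, C6 (S).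

Step 9
Reactants: 16 (1S,5S,6S,8R,9S,10S)-8,9-epoxy-6,10-dihydroxy-1,8-dimethyl-hydroazulane C4 ethylene ketal
Product: 17 (1S,5S,6S,8R,9S,10S)-8,9-epoxy-6,10-dihydroxy-1,8-dimethyl-hydroazulan-4-one
Conditions: PPTS (0.2 equiv), acetone/H2O (10:1), 40 °C
Reagents that add atoms: water, O
Why: Acid-catalysed hydrolysis of the cyclopentanone dioxolane under pyridinium catalysis, which should be mild enough for the trisubstituted oxirane and for the β-hydroxy ketone (no base, so no retro-aldol and no epimerisation at C5).

Step 10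
Reactants: 17 (1S,5S,6S,8R,9S,10S)-8,9-epoxy-6,10-dihydroxy-1,8-dimethyl-hydroazulan-4-one
Product: 19 (1S,4R,5S,6S,8R,9S,10S)-8,9-epoxy-4-isopropyl-1,8-dimethyl-hydroazulane-4,6,10-triol, via tris(chloromagnesium) alkoxide 18 (not isolated)
Conditions: i-PrMgCl (5 equiv), CeCl3 (5 equiv), THF, −78 to −40 °C; H2O
Reagents that add atoms: isopropylmagnesium chloride, CC(C)[Mg]Cl
Why: Organocerium (Imamoto) 1,2-addition, which suppresses enolisation and β-hydride reduction by the isopropyl reagent; the nucleophile enters the cyclopentanone anti to the adjacent C5–C6 bond and to the C1 methyl, so isopropyl ends cis to 5-H and C4 is set as R, with the two hydroxyls carried as alkoxides.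

Step 11
Reactants: 19 (1S,4R,5S,6S,8R,9S,10S)-8,9-epoxy-4-isopropyl-1,8-dimethyl-hydroazulane-4,6,10-triol; 20 angelic acid
Product: 22 the 6-O-angelate of 19, via mixed anhydride 21 (not isolated)
Conditions: 20 (1.5 equiv), 2,4,6-Cl3C6H2COCl, Et3N, toluene, rt; then 19, toluene, 75 °C (no DMAP)
Reagents that add atoms: none
Why: Yamaguchi mixed-anhydride esterification, run without a nucleophilic catalyst so that the Z geometry of the angeloyl group is kept; the C6 hydroxyl (flanked by CH and CH2) should react ahead of the neopentylic C10 hydroxyl next to quaternary C1 and ahead of the tertiary C4 hydroxyl.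

**Compound list**

1 | 2-bromo-3-methylcyclopent-2-en-1-one | CC1=C(Br)C(=O)CC1 | starting material
2 | 6-bromo-7-methyl-1,4-dioxaspiro[4.4]non-6-ene | CC1=C(Br)C2(CC1)OCCO2 | intermediate
3 | (7-methyl-1,4-dioxaspiro[4.4]non-6-en-6-yl)lithium | [Li]C1=C(C)CCC12OCCO2 | intermediate
4 | lithium (dimethylamino)(7-methyl-1,4-dioxaspiro[4.4]non-6-en-6-yl)methanolate | [Li]OC(N(C)C)C1=C(C)CCC12OCCO2 | intermediate
5 | 7-methyl-1,4-dioxaspiro[4.4]non-6-ene-6-carbaldehyde | O=CC1=C(C)CCC12OCCO2 | intermediate
6 | diisopinocampheylborinate of alcohol 7 | CC(=C)C[C@H](OB([C@@H]1C[C@@H]2C[C@@H](C2(C)C)[C@H]1C)[C@@H]1C[C@@H]2C[C@@H](C2(C)C)[C@H]1C)C1=C(C)CCC12OCCO2 | intermediate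
7 | (1S)-3-methyl-1-(7-methyl-1,4-dioxaspiro[4.4]non-6-en-6-yl)but-3-en-1-ol | CC(=C)C[C@H](O)C1=C(C)CCC12OCCO2 | intermediate
8 | sodium alkoxide of 7 | CC(=C)C[C@H](O[Na])C1=C(C)CCC12OCCO2 | intermediate
9 | 6-[(1S)-3-methyl-1-(prop-2-en-1-yloxy)but-3-en-1-yl]-7-methyl-1,4-dioxaspiro[4.4]non-6-ene | CC(=C)C[C@H](OCC=C)C1=C(C)CCC12OCCO2 | intermediate
10 | 7-methyl-6-[(2S)-4-methyl-3,6-dihydro-2H-pyran-2-yl]-1,4-dioxaspiro[4.4]non-6-ene | CC1=CCO[C@@H](C1)C1=C(C)CCC12OCCO2 | intermediate
11 | 10 lithiated at the allylic OCH2 carbon (C10; pyran C6) | CC1=CC([Li])O[C@@H](C1)C1=C(C)CCC12OCCO2 | intermediate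
12 | lithium alkoxide of 13 | CC1=C[C@@H](O[Li])[C@@]2(C)CCC3(OCCO3)C2=CC1 | intermediate
13 | (1S,10R)-bicyclic dienol: 10-OH, quaternary C1 (CH3), C5=C6 and C8=C9 (CH3 on C8), C4 ethylene ketal | CC1=C[C@@H](O)[C@@]2(C)CCC3(OCCO3)C2=CC1 | intermediate
14 | (1S,8R,9S,10S)-8,9-epoxy alcohol: oxirane syn to 10-OH, C5=C6, C4 ethylene ketal | C12=CC[C@@]3(C)O[C@H]3[C@@H](O)[C@@]1(C)CCC24OCCO4 | intermediate
15 | oxaborinane bridging O10 and C6 through B–H (C5–H and C6–B on the 10-O face) | [BH]4[C@H]1C[C@@]2(C)O[C@H]2[C@@H](O4)[C@@]2(C)CCC3(OCCO3)[C@H]12 | intermediate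
16 | (1S,5S,6S,8R,9S,10S)-8,9-epoxy-6,10-diol, trans-fused, C4 ethylene ketal | O[C@H]1C[C@@]2(C)O[C@H]2[C@@H](O)[C@@]2(C)CCC3(OCCO3)[C@H]12 | intermediate
17 | (1S,5S,6S,8R,9S,10S)-8,9-epoxy-6,10-dihydroxy-1,8-dimethyl-hydroazulan-4-one | O[C@H]1C[C@@]2(C)O[C@H]2[C@@H](O)[C@@]2(C)CCC(=O)[C@H]12 | intermediate
18 | tris(chloromagnesium) alkoxide of 19 | Cl[Mg]O[C@H]1C[C@@]2(C)O[C@H]2[C@@H](O[Mg]Cl)[C@@]2(C)CC[C@@](O[Mg]Cl)(C(C)C)[C@H]12 | intermediate
19 | (1S,4R,5S,6S,8R,9S,10S)-8,9-epoxy-4-isopropyl-1,8-dimethyl-hydroazulane-4,6,10-triol | O[C@H]1C[C@@]2(C)O[C@H]2[C@@H](O)[C@@]2(C)CC[C@@](O)(C(C)C)[C@H]12 | intermediate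
20 | angelic acid, (2Z)-2-methylbut-2-enoic acid | C/C=C(/C)C(=O)O | starting material
21 | angelic 2,4,6-trichlorobenzoic anhydride | C/C=C(/C)C(=O)OC(=O)c1c(Cl)cc(Cl)cc1Cl | intermediate
22 | 6-O-angelate of 19 | C/C=C(/C)C(=O)O[C@H]1C[C@@]2(C)O[C@H]2[C@@H](O)[C@@]2(C)CC[C@@](O)(C(C)C)[C@H]12 | target

**Totals**

Total step count: 11. Longest linear sequence: 11 steps (1 to 22).

**Steps most likely to fail**

1. Step 6 (key step). What may go wrong: lithiation at C6–H or at an allylic methyl instead of C10; a radical [1,2]-shift (ring contraction to a cyclopentenol) or a [1,4]-shift outrunning the strained bicyclic [2,3] transition state; or no rearrangement before the anion decomposes. Fallback, from 9 back to 13: the sigmatropic shift is run before the ring exists. Allyl ether 9 is deprotonated at the O-allyl CH2 (n-BuLi, THF, −78 °C) and undergoes the ordinary acyclic [2,3]-Wittig rearrangement of a bis-allylic ether to the open-chain trienol F1. The substituent on C5 (the ketal carbon C4) should push the methallyl group on C6 into the pseudo-axial position, as in Still-type rearrangements of 2-substituted allyl ethers. That gives the C5=C6 isomer with C7 cis to C1 and the same C6-to-C1 chirality transfer, and an exo vinyl group gives the 10R carbinol. Ring-closing metathesis of F1 between the vinyl group and the 1,1-disubstituted alkene (second-generation Grubbs catalyst, CH2Cl2, 40 °C) then closes the seven-membered ring to 13; only the isomer with C7 cis to C1 can cyclise.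

2. Step 8. What may go wrong: poor facial selectivity. The C1 methyl is only pseudo-equatorial on the seven-membered ring, so free borane may add from the methyl face and give the cis-fused C5/C6 diastereomer; slow reduction of the oxirane is a second risk. Fallback, from 14 back to 16: the hydride and the C6 heteroatom are delivered from a silicon tether on the C10 oxygen. Silylation of 14 with 1,1,3,3-tetramethyldisilazane gives the dimethylsilyl ether F2. Intramolecular hydrosilylation with Pt2[(CH2=CHSiMe2)2O]3 (zerovalent platinum, THF, 50 °C) should occur in the endo mode, silicon to C6 and hydrogen to C5 on the tether face, because C5 is fully substituted, and gives the cyclic siloxane F3. Tamao–Fleming oxidation (H2O2, KF, KHCO3, THF/MeOH) replaces silicon by hydroxyl with retention and gives 16.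

3. Step 11. What may go wrong: competing acylation of the C10 hydroxyl, and Z-to-E isomerisation of the angeloyl group (to the tiglate) under the forcing conditions a hindered alcohol needs. Fallback, from 19 back to 22: the Z-alkene is built after the ester bond. Triol 19 is acylated at the C6 hydroxyl with the small, unhindered 2-[bis(2,2,2-trifluoroethoxy)phosphoryl]propanoic acid (EDC, DMAP, CH2Cl2, 0 °C), at a temperature where the C6/C10 difference is largest, to give the phosphonate ester F4. Still–Gennari olefination of F4 with acetaldehyde (KHMDS in excess to cover the free hydroxyls, 18-crown-6, THF, −78 °C) forms the Z-trisubstituted alkene and gives 22.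

Further compounds
F1 | step 6 | (1R)-1-[(6E,7S)-7-methyl-6-(3-methylbut-3-en-1-ylidene)-1,4-dioxaspiro[4.4]nonan-7-yl]prop-2-en-1-ol (open-chain trienol; C7 cis to C1 across C5=C6) | C=C[C@@H](O)[C@@]1(C)CCC2(OCCO2)/C1=C/CC(C)=C
F2 | step 8 | 10-O-dimethylsilyl ether of 14 | C12=CC[C@@]3(C)O[C@H]3[C@@H](O[SiH](C)C)[C@@]1(C)CCC24OCCO4
F3 | step 8 | cyclic siloxane bridging O10 and C6 through SiMe2 (C5–H and C6–Si on the 10-O face), C4 ethylene ketal | C[Si]4(C)[C@H]1C[C@@]2(C)O[C@H]2[C@@H](O4)[C@@]2(C)CCC3(OCCO3)[C@H]12
F4 | step 11 | 6-O-{2-[bis(2,2,2-trifluoroethoxy)phosphoryl]propanoyl} ester of 19 | CC(C(=O)O[C@H]1C[C@@]2(C)O[C@H]2[C@@H](O)[C@@]2(C)CC[C@@](O)(C(C)C)[C@H]12)P(=O)(OCC(F)(F)F)OCC(F)(F)F
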